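**Retrosynthetic overview**

1. Pyranone ring first: aldehyde 1 and ylide 2 give, through cinnamate 3, 6-bromo-7-methoxycoumarin 4 (Wittig, then lactonisation).
2. Oxirane ring second, on the other fragment: prenol 5 → epoxy alcohol 6 (asymmetric epoxidation fixes C2') → epoxy aldehyde 7.
3. Key disconnection, aryl–C1' bond of ketone 8: bromide 4 plus the formyl carbon of 7 used as an acyl-anion equivalent; both carbons are electrophiles in their normal reactivity.
4. C1' is set by chelation-controlled reduction (9), O1' is acylated with anhydride 10 (11), and the oxirane is opened by water at C3' to give diol ester 12; no ring is formed after the oxirane.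

Assumption: side-chain carbons are called C1' (benzylic), C2' and C3' (the C(CH3)2 carbon); 1, 2, 5, 10 and all reagents are bought. The target is (1'R,2'R), i.e. the anti (erythro) 1',2'-dioxygen pattern.

**Route**

Step 1
Reactants: 1 5-bromo-2-hydroxy-4-methoxybenzaldehyde; 2 ethyl (triphenylphosphoranylidene)acetate
Product: 4 6-bromo-7-methoxy-2H-chromen-2-one, via cinnamate ester 3 (not isolated)
Conditions: N,N-diethylaniline, reflux (215 °C), 5 h
Reagents that add atoms: none
Why: Wittig olefination of the salicylaldehyde gives the hydroxycinnamate, which at this temperature isomerises E to Z and lactonises with loss of ethanol (thermal Wittig coumarin synthesis); no stereocentre is involved.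

Step 2
Reactants: 5 3-methylbut-2-en-1-ol (prenol)
Product: 6 [(2R)-3,3-dimethyloxiran-2-yl]methanol
Conditions: Ti(OiPr)4 (5 mol%), D-(−)-diethyl tartrate (6 mol%), t-BuOOH (1.5 equiv), 4 Å MS, CH2Cl2, −20 °C
Reagents that add atoms: tert-butyl hydroperoxide, CC(C)(C)OO
Why: Katsuki–Sharpless asymmetric epoxidation; the Ti(OiPr)4–D-tartrate catalyst delivers the peroxide oxygen to the enantioface that gives the 2R epoxy alcohol (the L-tartrate gives the 2S series), and this fixes C2' of the target.

Step 3
Reactants: 6 [(2R)-3,3-dimethyloxiran-2-yl]methanol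
Product: 7 (2S)-3,3-dimethyloxirane-2-carbaldehyde
Conditions: Pr4N[RuO4] (5 mol%), N-methylmorpholine N-oxide (1.5 equiv), 4 Å MS, CH2Cl2, 0 °C to rt; silica plug, cold concentration, used at once
Reagents that add atoms: none
Why: Ley–Griffith oxidation stops at the aldehyde under neutral anhydrous conditions; the oxirane survives and its carbon cannot enolise, so the stereocentre is untouched (the descriptor changes from R to S only because CHO outranks C3).

Step 4
Reactants: 4 6-bromo-7-methoxy-2H-chromen-2-one; 7 (2S)-3,3-dimethyloxirane-2-carbaldehyde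
Product: 8 6-{[(2S)-3,3-dimethyloxiran-2-yl]carbonyl}-7-methoxy-2H-chromen-2-one
Conditions: 7 (2.5 equiv), Ir[dF(CF3)ppy]2(dtbbpy)PF6 (1 mol%), NiBr2(MeOCH2CH2OMe) (10 mol%), 4,4'-di-tert-butyl-2,2'-bipyridine (10 mol%), quinuclidine (10 mol%), K2CO3 (1.5 equiv), 1,4-dioxane, blue LEDs, 25 °C
Reagents that add atoms: none
Why: Photoredox/hydrogen-atom-transfer/nickel aldehyde C–H arylation: the quinuclidinium radical cation abstracts the hydridic formyl hydrogen of 7, the nucleophilic acyl radical (an acyl-anion equivalent, so the normally electrophilic formyl carbon reacts with reversed polarity) is captured by the NiBr2-derived catalyst that has inserted into the C–Br bond of 4, and reductive elimination joins two formerly electrophilic carbons; the oxirane C–H is too strong to be abstracted and C2' cannot enolise, so its configuration is kept.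

Step 5
Reactants: 8 6-{[(2S)-3,3-dimethyloxiran-2-yl]carbonyl}-7-methoxy-2H-chromen-2-one
Product: 9 6-{(R)-[(2R)-3,3-dimethyloxiran-2-yl](hydroxy)methyl}-7-methoxy-2H-chromen-2-one
Conditions: Zn(BH4)2 (1.2 equiv), Et2O/THF, −30 °C; aq. NH4Cl
Reagents that add atoms: none
Why: Chelation-controlled hydride reduction: Zn bridges the ketone and oxirane oxygens in a five-membered chelate and hydride enters from the face away from C3', which gives the anti (erythro) epoxy alcohol and sets C1' as R; the lactone is not reduced by this reagent at low temperature.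

Step 6
Reactants: 9 6-{(R)-[(2R)-3,3-dimethyloxiran-2-yl](hydroxy)methyl}-7-methoxy-2H-chromen-2-one; 10 3-methylbutanoic anhydride
Product: 11 (R)-[(2R)-3,3-dimethyloxiran-2-yl](7-methoxy-2-oxo-2H-chromen-6-yl)methyl 3-methylbutanoate
Conditions: 10 (1.5 equiv), Et3N, DMAP (10 mol%), CH2Cl2, 0 °C to rt
Reagents that add atoms: none
Why: DMAP-catalysed acyl transfer to the only hydroxyl group; no bond to a stereocentre is broken, and the oxirane keeps O2' and O3' masked so that only O1' is esterified.

Step 7
Reactants: 11 (R)-[(2R)-3,3-dimethyloxiran-2-yl](7-methoxy-2-oxo-2H-chromen-6-yl)methyl 3-methylbutanoate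
Product: 12 (1R,2R)-2,3-dihydroxy-1-(7-methoxy-2-oxo-2H-chromen-6-yl)-3-methylbutyl 3-methylbutanoate
Conditions: HClO4 (5 mol%), THF/H2O 3:1, 0 °C
Reagents that add atoms: water, O
Why: Acid-catalysed epoxide hydrolysis: the protonated oxirane opens at the tertiary carbon C3' (SN1-like) and water adds there, so the C2'–O bond is never broken and C2' stays R; dilute acid at 0 °C leaves the ester and lactone intact.

**Compound list**

1 | 5-bromo-2-hydroxy-4-methoxybenzaldehyde | COc1cc(O)c(C=O)cc1Br | starting material
2 | ethyl (triphenylphosphoranylidene)acetate | CCOC(=O)C=P(c1ccccc1)(c1ccccc1)c1ccccc1 | starting material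
3 | ethyl (2E)-3-(5-bromo-2-hydroxy-4-methoxyphenyl)prop-2-enoate | CCOC(=O)/C=C/c1cc(Br)c(OC)cc1O | intermediate
4 | 6-bromo-7-methoxy-2H-chromen-2-one | COc1cc2oc(=O)ccc2cc1Br | intermediate
5 | 3-methylbut-2-en-1-ol | CC(C)=CCO | starting material
6 | [(2R)-3,3-dimethyloxiran-2-yl]methanol | OC[C@H]1OC1(C)C | intermediate
7 | (2S)-3,3-dimethyloxirane-2-carbaldehyde | O=C[C@H]1OC1(C)C | intermediate
8 | 6-{[(2S)-3,3-dimethyloxiran-2-yl]carbonyl}-7-methoxy-2H-chromen-2-one | COc1cc2oc(=O)ccc2cc1C(=O)[C@H]3OC3(C)C | intermediate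
9 | 6-{(R)-[(2R)-3,3-dimethyloxiran-2-yl](hydroxy)methyl}-7-methoxy-2H-chromen-2-one | COc1cc2oc(=O)ccc2cc1[C@@H](O)[C@H]3OC3(C)C | intermediate
10 | 3-methylbutanoic anhydride | CC(C)CC(=O)OC(=O)CC(C)C | starting material
11 | (R)-[(2R)-3,3-dimethyloxiran-2-yl](7-methoxy-2-oxo-2H-chromen-6-yl)methyl 3-methylbutanoate | COc1cc2oc(=O)ccc2cc1[C@@H](OC(=O)CC(C)C)[C@H]3OC3(C)C | intermediate
12 | (1R,2R)-2,3-dihydroxy-1-(7-methoxy-2-oxo-2H-chromen-6-yl)-3-methylbutyl 3-methylbutanoate | COc1cc2oc(=O)ccc2cc1[C@@H](OC(=O)CC(C)C)[C@@H](O)C(C)(C)O | target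

**Step count**

Total: 7 steps. Longest linear sequence: 6 steps (5 → 6 → 7 → 8 → 9 → 11 → 12).

**Steps most likely to fail, with fallbacks**

Risk 1, step 4. An oxirane-carbaldehyde has not been used as the acyl donor in this coupling; cyclopropane-type aldehydes are the nearest precedent. The iridium sensitiser may also trigger [2+2] dimerisation of the coumarin or rearrangement of the epoxy ketone, and acyl radicals can add to the coumarin C3=C4 bond. The fallback drops the photochemical acyl coupling and builds the same ketone thermally, setting out from 4. Miyaura borylation (PdCl2(dppf), bis(pinacolato)diboron, KOAc, dioxane, 90 °C) gives 7-methoxy-6-(4,4,5,5-tetramethyl-1,3,2-dioxaborolan-2-yl)-2H-chromen-2-one F1. Rhodium-catalysed 1,2-addition of F1 to aldehyde 7 ([Rh(cod)OH]2, dioxane/H2O, 50 °C) gives the C1'-epimeric carbinol mixture 6-{(RS)-[(2R)-3,3-dimethyloxiran-2-yl](hydroxy)methyl}-7-methoxy-2H-chromen-2-one F2. F2 is oxidised without separation (Dess–Martin periodinane, NaHCO3, CH2Cl2) and the sequence comes back to the route at 8.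

Risk 2, step 5. The ortho-methoxy group can compete with the oxirane oxygen for zinc and erode the anti selectivity. The fallback stops relying on the hydride face and makes both epimers converge, setting out from 8. Reduction with NaBH4/CeCl3·7H2O in MeOH at −40 °C gives 9 together with its separable C1' epimer 6-{(S)-[(2R)-3,3-dimethyloxiran-2-yl](hydroxy)methyl}-7-methoxy-2H-chromen-2-one F3. Compound 9 goes on through step 6. F3 is esterified with inversion at C1' under Mitsunobu conditions (PPh3, diisopropyl azodicarboxylate, 3-methylbutanoic acid, toluene, 0 °C). Both streams come back to the route at 11.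

Risk 3, step 7. The neighbouring ester carbonyl can capture the developing C3' cation (dioxanylium ion), which would move the acyl group to O3'. The electron-rich benzylic ester may also ionise under acid. The fallback unmasks the diol without a cation next to the ester, setting out from 9. Acetone with catalytic BF3·OEt2 at −20 °C converts the oxirane into the acetonide; acetone oxygen attacks C3' and the C2'–O bond is retained. This gives 6-{(R)-hydroxy[(4R)-2,2,5,5-tetramethyl-1,3-dioxolan-4-yl]methyl}-7-methoxy-2H-chromen-2-one F4. Acylation with 10 (Et3N, DMAP, CH2Cl2) gives (R)-(7-methoxy-2-oxo-2H-chromen-6-yl)[(4R)-2,2,5,5-tetramethyl-1,3-dioxolan-4-yl]methyl 3-methylbutanoate F5. Mild acetal hydrolysis (AcOH/H2O 4:1, 40 °C) comes back to the route at 12.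

**Further compounds**

F1 | step 4 | 7-methoxy-6-(4,4,5,5-tetramethyl-1,3,2-dioxaborolan-2-yl)-2H-chromen-2-one | COc1cc2oc(=O)ccc2cc1B3OC(C)(C)C(C)(C)O3
F2 | step 4 | 6-{(RS)-[(2R)-3,3-dimethyloxiran-2-yl](hydroxy)methyl}-7-methoxy-2H-chromen-2-one (mixture of 9 and its C1' epimer) | COc1cc2oc(=O)ccc2cc1C(O)[C@H]3OC3(C)C
F3 | step 5 | 6-{(S)-[(2R)-3,3-dimethyloxiran-2-yl](hydroxy)methyl}-7-methoxy-2H-chromen-2-one | COc1cc2oc(=O)ccc2cc1[C@H](O)[C@H]3OC3(C)C
F4 | step 7 | 6-{(R)-hydroxy[(4R)-2,2,5,5-tetramethyl-1,3-dioxolan-4-yl]methyl}-7-methoxy-2H-chromen-2-one | COc1cc2oc(=O)ccc2cc1[C@@H](O)[C@H]3OC(C)(C)OC3(C)C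
F5 | step 7 | (R)-(7-methoxy-2-oxo-2H-chromen-6-yl)[(4R)-2,2,5,5-tetramethyl-1,3-dioxolan-4-yl]methyl 3-methylbutanoate | COc1cc2oc(=O)ccc2cc1[C@@H](OC(=O)CC(C)C)[C@H]3OC(C)(C)OC3(C)C
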